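# Total synthesis proposal for CNP0111873.1 (34) by epoxy-polyene bicyclisation and late bridging

## Analysis of the target

The target 34 is a sesquiterpenoid triacetate in which a cyclohexane (ring A) is fused to a tricyclo[2.2.1.0(2,6)]heptane (nortricyclene) cage. Its eleven skeletal carbons are lettered along the chain: C-a (quaternary, bears CH2OAc), C-b (CH2), C-c (CHOH), C-d (CHOAc), C-e (CMe2), C-f (quaternary), C-g (CH2), C-h and C-i (cyclopropane CH, C-h bonded to C-g and C-i bonded to C-a), C-j (cyclopropane carbon with the methyl group) and C-k (CHOAc). In the cage C-f is the apex, C-a, C-g and C-k are the three one-carbon bridges and C-h, C-i, C-j form the cyclopropane; ring A (C-a to C-f) shares the C-a–C-f bond with the cage. There are eight stereocentres (C-a, C-c, C-d, C-f, C-h, C-i, C-j, C-k). The cage fixes C-h, C-i and C-j once C-a and C-f are set, so the free elements are three: CH2OAc on C-a points to the C-g side and away from C-k; the acetate on C-k points toward C-g and away from C-a; the cis-diol unit lies on the ring-A face that carries CH2OAc, with the free hydroxyl axial on C-c and the acetate equatorial on C-d. The sensitive groups are the strained cyclopropane (acids, electrophiles), the cyclopropylcarbinyl acetate on C-k (ionisation) and the cis hydroxy acetate (acyl migration). The synthesis is hard because of three contiguous fully substituted carbons (C-e, C-f, C-a) with a fourth at C-j, the strain of the cage, and the need to leave one hindered hydroxyl free beside three acetates. The strategy rests on one feature: removal of C-k and of the C-h–C-i bond leaves a trans-decalin (ring A plus ring B = C-a, C-f, C-g, C-h, C-j, C-i) with oxygen on C-d beside the CMe2 carbon and trans one-carbon arms on both ring-fusion carbons, which is the pattern an epoxide-initiated polyene cyclisation produces.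

## Retrosynthetic reasoning

**Acetate pattern (34 from 32 from 29).** The last bond cut is the acetate on C-d. In diol 32 the C-d hydroxyl is equatorial and the C-c hydroxyl is axial between two syn-axial carbon groups, so acylation can be steered to C-d. The two acetates on CH2O and C-k need forcing conditions and are therefore put on tetraol 29 while the ring-A diol is masked.

**Ring-A diol (29 from 26).** Both C–O bonds at C-c and C-d are cut back to the olefin of 26. The diol sits on the more hindered ring-A face (the face of CH2OAc and of the axial methyl), the opposite of what a direct osmylation would give. The forward reaction must therefore be a Woodward-type sequence, in which trans-diaxial addition is followed by inversion through a neighbouring acetate.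

**Cyclopropane (24 from 21 from 20).** The C-h–C-i bond is the only cage bond between two carbons that carry no heteroatom. It is cut to a carbene at C-h and a C–H bond at C-i, that is to tosylhydrazone 21 of ketone 20. This places the carbonyl exactly where hydroboration of a ring-B olefin puts oxygen.

**One-carbon bridge (20 from 18).** The C-j–C-k bond is cut as an aldol bond: C-k is the aldehyde carbon on C-f and C-j is the methyl-bearing alpha carbon of the ring-B ketone in 18. The forward step has to form a norbornanone against strain, so it must be a silyl-transfer (Mukaiyama) aldol that cannot revert.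

**Adjustment of the decalin (18 back to 12).** The ring-B ketone comes from the trisubstituted olefin of 12 by hydroboration and oxidation (15 to 18). The ring-A olefin is made from the carbinol of 12 through ketone 13 and enol triflate 14; the triflate hides the ring-A olefin from borane and is reduced afterwards (16). The aldehyde is unveiled (17, 18) only when ring A holds no enolisable carbonyl, because C-c could otherwise bridge to C-k just as C-j does.

**Key disconnection (12 from 11).** The C-e–C-f and C-a–C-i bonds are cut together. This leads to acyclic epoxy-triene 11, in which the epoxide is the only stereocentre and the E geometry of the tetrasubstituted olefin encodes the trans relation of the two CH2O arms. The forward step closes both rings and sets both quaternary ring-fusion carbons.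

**Epoxide (11 from 10).** The epoxide oxygen is removed to give triene 10; the forward reaction must pick the prenyl terminus among three olefins and one of its faces.

**Tetrasubstituted olefin (10 from 7 and 9; 7 from 6; 6 from 2 and 4; 2 from 1).** The butenyl group is cut off as zinc reagent 9 (from bromide 8) and vinyl iodide 7. The iodide and the homoprenyl group are then removed together, which leads to alkynol 2 and Grignard reagent 4 (from bromide 3). Anti addition across the alkyne, directed by the free hydroxyl, puts the two CH2O groups trans. 2 is the monosilyl ether of diol 1.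

## Alternatives that were turned down

**Alternative 1:** The disconnection removes three cage bonds at once (C-a–C-i, C-h–C-j and the C–O bond at C-k). It leads back to a ring-A spiro-epoxide at C-a next to a methylcyclohexadiene that is spiro-linked at C-f. In the forward key step a Lewis acid ionises the epoxide at C-a, the cation bonds to the inner diene carbon C-i, the homoallylic cation at C-h closes the three-membered ring onto C-j, and acetate quenches the cyclopropylcarbinyl cation at C-k. The product is cage monoacetate A1, with free CH2OH and the ring-A diol held as a carbonate.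
- For: the whole cage, the quaternary C-a and the C-k acetate arise in one operation, and the ring-A diol is already present, so no hydroxylation on the hindered face is needed. On step count after the key step and on the oxidation pattern it is clearly stronger than the chosen route.
- Against: the first C–C bond must form at an internal diene carbon and leaves a secondary, non-allylic cation. The usual fate of a 2,2-disubstituted epoxide under such acids is hydride shift to an aldehyde or a 1,2-shift from the neighbouring spiro carbon. The face of the diene and the face of acetate capture are decided inside the cascade with no control element beyond the developing cage, and cyclopropylcarbinyl cations readily give ring-opened or ring-expanded esters. The substrate, with two adjacent spiro quaternary carbons and an isomerisation-prone diene, is itself a long synthesis.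
- Comparison: the chosen strategy offers C–C bond formations that each follow normal polarity, and a single early source of absolute configuration.

**Alternative 2:** The disconnection is the C-e–C-f bond; ring A is closed last onto a preformed five-membered ring (C-a, C-f, C-k, C-j, C-i). In the forward key step anodic oxidation of a silyloxydiene gives a radical cation that a tethered enol ether attacks through its dimethyl-substituted carbon. The product is cis-fused hydrindenone ketal A2 (C-d as ketal, C-c as an acetal-protected alcohol, C-k as the enone carbonyl).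
- For: a bond to the fully substituted C-e is made under mild, non-acidic conditions. Ring A arrives with both oxygens, which is equal or stronger than the chosen route on this point and avoids a strained aldol. The enone is a good handle for a later intramolecular cyclopropanation.
- Against: the coupling joins a tetrasubstituted enol ether carbon to a carbon next to a quaternary centre. In A2 C-f is still a CH, so the C-g–C-h unit must be attached later by alkylation at a ring-fusion carbon alpha to the ketone, with facial control and C- versus O-alkylation open. The C-d ketal and the C-k carbonyl each need a stereoselective reduction, the latter from the more hindered side.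
- Comparison: the chosen strategy sets C-a and C-f together, stereospecifically from olefin geometry.

**Alternative 3:** The disconnection is the C-a–C-f bond, made by ring contraction of a homologous tricyclo[3.2.1.0(2,7)]octane alpha-diazoketone in which the future CH2OAc carbon sits in the ring as the carbonyl group. In the forward key step irradiation in an alcohol triggers a Wolff rearrangement: C-f migrates to the diazo carbon C-a and the ketene is trapped as the ester. The product is nortricyclanone ester A3, which carries the C-e to C-b chain with its diol acetonide on C-f and a ketone at C-k.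
- For: the strain is introduced in a step driven by loss of nitrogen, which is thermodynamically more comfortable than the aldol and carbene steps of the chosen route. C-c and C-d come from a preformed diol, and the ester carbon maps onto CH2OAc.
- Against: a larger, fully substituted cage must be built and then shrunk. Diazo transfer has to occur beside a ketone flanked by quaternary carbons. Ring A must then be closed by alkylating the ester enolate at the cage carbon C-a, which makes that quaternary centre late. The C-k ketone must be reduced from the side of C-a, the more hindered one.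
- Comparison: it is stronger on thermodynamics and on early ring-A oxygenation but weaker on step economy; the chosen strategy builds two rings and two quaternary centres in one step from an acyclic precursor five steps from commercial materials.

Key step: step 6

Remark: TBS = tert-butyldimethylsilyl, TIPS = triisopropylsilyl, Tf = trifluoromethanesulfonyl, Ts = 4-methylphenylsulfonyl; decalins 12–19 keep the locants of 12 (C-1 = C-e, C-2 = C-d, C-3 = C-c, C-4 = C-b, C-4a = C-a, C-5 = C-i, C-6 = C-j, C-7 = C-h, C-8 = C-g, C-8a = C-f).

Remark: 15–18 are drawn as the diastereomer expected from hydroboration anti to the axial CH2OTBS group; these two ring-B centres are erased in steps 12 and 13, so their configuration does not matter.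

Remark: the L-fructose-derived enantiomer of the Shi ketone is assumed to be purchasable (it is otherwise made from L-sorbose).

## Route

Step 1
Reactants: 1 but-2-yne-1,4-diol
Product: 2 4-[(tert-butyldimethylsilyl)oxy]but-2-yn-1-ol
Conditions: NaH (1.0 equiv), THF, 0 °C to rt; TBSCl (1.0 equiv)
Reagents that add atoms: tert-butyl(chloro)dimethylsilane, CC(C)(C)[Si](C)(C)Cl
Why: Monosilylation of a symmetrical diol through its sparingly soluble monosodium alkoxide; the remaining hydroxyl is needed to direct the carbometalation.

Step 2
Reactants: 2 4-[(tert-butyldimethylsilyl)oxy]but-2-yn-1-ol; 3 5-bromo-2-methylpent-2-ene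
Product: 6 (2Z)-4-[(tert-butyldimethylsilyl)oxy]-3-iodo-2-(4-methylpent-3-en-1-yl)but-2-en-1-ol, via homoprenylmagnesium bromide 4 (not isolated), via oxamagnesacycle 5 (not isolated)
Conditions: 3 (3 equiv), Mg, THF; then 2, CuI (10 mol%), THF, −10 °C to rt; then I2, −40 to 0 °C
Reagents that add atoms: iodine, II
Why: Alkoxide-directed anti carbomagnesiation of a propargylic alcohol: the alkyl group adds to the alkyne carbon next to CH2O–, and magnesium ends on the distal carbon inside a five-membered chelate, hence cis to CH2O–. Iodinolysis occurs with retention, so the two CH2O groups are trans, as the cyclisation requires.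

Step 3
Reactants: 6 (2Z)-4-[(tert-butyldimethylsilyl)oxy]-3-iodo-2-(4-methylpent-3-en-1-yl)but-2-en-1-ol
Product: 7 (2Z)-1-[(tert-butyldimethylsilyl)oxy]-2-iodo-3-(4-methylpent-3-en-1-yl)-4-[(triisopropylsilyl)oxy]but-2-ene
Conditions: TIPSCl, imidazole, DMF, rt
Reagents that add atoms: chlorotri(propan-2-yl)silane, CC(C)[Si](Cl)(C(C)C)C(C)C
Why: Routine silylation of a primary allylic alcohol; the future C-k arm now carries the acid-labile TBS group and the future CH2OAc arm the more robust TIPS group.

Step 4
Reactants: 7 (2Z)-1-[(tert-butyldimethylsilyl)oxy]-2-iodo-3-(4-methylpent-3-en-1-yl)-4-[(triisopropylsilyl)oxy]but-2-ene; 8 4-bromo-2-methylbut-1-ene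
Product: 10 (2E)-1-[(tert-butyldimethylsilyl)oxy]-2-(3-methylbut-3-en-1-yl)-3-(4-methylpent-3-en-1-yl)-4-[(triisopropylsilyl)oxy]but-2-ene, via alkylzinc bromide 9 (not isolated)
Conditions: 8, Zn, LiCl, THF, 40 °C; then 7, PdCl2(dppf) (5 mol%), THF, 50 °C
Reagents that add atoms: none
Why: Negishi sp2–sp3 coupling with retention of olefin geometry; the chelating ferrocenyl diphosphine favours reductive elimination over beta-hydride elimination of the primary alkyl group.

Step 5
Reactants: 10 (2E)-1-[(tert-butyldimethylsilyl)oxy]-2-(3-methylbut-3-en-1-yl)-3-(4-methylpent-3-en-1-yl)-4-[(triisopropylsilyl)oxy]but-2-ene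
Product: 11 (3S)-3-[(3E)-4-{[(tert-butyldimethylsilyl)oxy]methyl}-7-methyl-3-{[(triisopropylsilyl)oxy]methyl}octa-3,7-dien-1-yl]-2,2-dimethyloxirane
Conditions: L-fructose-derived Shi ketone (30 mol%), KHSO5 (Oxone), K2CO3, Bu4NHSO4, MeCN/CH2(OMe)2/aq. Na2B4O7 buffer (pH 10.5), 0 °C
Reagents that add atoms: potassium peroxymonosulfate (KHSO5), OOS(=O)(=O)[O-].[K+]
Why: Shi epoxidation; the bulky chiral dioxirane should prefer the unhindered, electron-rich trisubstituted terminus over the tetrasubstituted olefin (shielded, and deactivated by two allylic oxygens) and over the 1,1-disubstituted olefin. The ketone enantiomer from L-fructose delivers oxygen through the spiro transition state to the face that gives the (S)-epoxide.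

Step 6
Reactants: 11 (3S)-3-[(3E)-4-{[(tert-butyldimethylsilyl)oxy]methyl}-7-methyl-3-{[(triisopropylsilyl)oxy]methyl}octa-3,7-dien-1-yl]-2,2-dimethyloxirane
Product: 12 (2S,4aS,8aS)-8a-{[(tert-butyldimethylsilyl)oxy]methyl}-1,1,6-trimethyl-4a-{[(triisopropylsilyl)oxy]methyl}-1,2,3,4,4a,5,8,8a-octahydronaphthalen-2-ol
Conditions: MeAlCl2 (2.2 equiv), CH2Cl2, −78 °C; then Et3N/MeOH, aq. NaHCO3
Reagents that add atoms: none
Why: MeAlCl2 binds the epoxide oxygen and the C-e–O bond breaks as the tetrasubstituted olefin attacks through C-f (ring A, 6-endo), the charge that builds at tertiary C-a is taken up by the terminal methylene C-i of the isopropenyl group (ring B, 6-endo), and the tertiary cation at C-j loses a proton. The closest known reaction type is the Lewis-acid bicyclisation of terminal epoxy-polyenes to 3-hydroxy trans-decalins of the drimane type, here with the less common tetrasubstituted central olefin. C-d keeps the configuration of the epoxide and its oxygen sits equatorial in the chair that forms ring A. C-f and C-a are set by antiperiplanar addition to the two faces of the E olefin in a chair–chair array, so that the rings are trans-fused and CH2OTBS (on C-f, opposite to the hydroxyl) and CH2OTIPS (on C-a) end up trans-diaxial. The step needs 6-endo and not 5-exo closure of the first ring although either mode would leave a tertiary cation; the chair array, and the fact that only a cation at C-a can be reached by the tethered olefin through a six-membered ring, should secure it. It also needs olefin attack to outrun the hydride shift that turns an opened epoxide into a ketone, hence the strong Lewis acid at low temperature, and it needs C-a to meet no competing internal nucleophile, hence bulky silyl ethers and no ester or benzyl ether on the arms. Proton loss should favour the C-h=C-j olefin, the more stable position in a trans-decalin; the C-i=C-j isomer would reach the same cage by the same later steps, and an exocyclic isomer can be moved into the ring with catalytic TsOH at the stage of 12.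

Step 7
Reactants: 12 (2S,4aS,8aS)-8a-{[(tert-butyldimethylsilyl)oxy]methyl}-1,1,6-trimethyl-4a-{[(triisopropylsilyl)oxy]methyl}-1,2,3,4,4a,5,8,8a-octahydronaphthalen-2-ol
Product: 13 (4aS,8aS)-8a-{[(tert-butyldimethylsilyl)oxy]methyl}-1,1,6-trimethyl-4a-{[(triisopropylsilyl)oxy]methyl}-3,4,4a,5,8,8a-hexahydronaphthalen-2(1H)-one
Conditions: Dess–Martin periodinane, NaHCO3, CH2Cl2, rt
Reagents that add atoms: none
Why: Dess–Martin oxidation of the hindered secondary alcohol; the C-d stereocentre has relayed its chirality to C-a and C-f and is rebuilt in step 18.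

Step 8
Reactants: 13 (4aS,8aS)-8a-{[(tert-butyldimethylsilyl)oxy]methyl}-1,1,6-trimethyl-4a-{[(triisopropylsilyl)oxy]methyl}-3,4,4a,5,8,8a-hexahydronaphthalen-2(1H)-one
Product: 14 (4aS,8aS)-8a-{[(tert-butyldimethylsilyl)oxy]methyl}-1,1,6-trimethyl-4a-{[(triisopropylsilyl)oxy]methyl}-1,4,4a,5,8,8a-hexahydronaphthalen-2-yl trifluoromethanesulfonate
Conditions: KN(SiMe3)2, THF, −78 °C; PhNTf2, −78 to 0 °C
Reagents that add atoms: N-phenylbis(trifluoromethanesulfonimide), O=S(=O)(N(c1ccccc1)S(=O)(=O)C(F)(F)F)C(F)(F)F
Why: The ketone can enolise only toward C-c because C-e is quaternary, so O-triflation of the potassium enolate gives a single enol triflate. It is a masked ring-A olefin that is electron-poor and inert to borane.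

Step 9
Reactants: 14 (4aS,8aS)-8a-{[(tert-butyldimethylsilyl)oxy]methyl}-1,1,6-trimethyl-4a-{[(triisopropylsilyl)oxy]methyl}-1,4,4a,5,8,8a-hexahydronaphthalen-2-yl trifluoromethanesulfonate
Product: 15 8a-[(TBS-oxy)methyl]-7-hydroxy-1,1,6-trimethyl-4a-[(TIPS-oxy)methyl]-1,4,4a,5,6,7,8,8a-octahydronaphthalen-2-yl trifluoromethanesulfonate (6-CH3 and 7-OH equatorial and trans; ring fusion as in 12)
Conditions: BH3·THF, THF, 0 °C to rt; then NaBO3·4H2O, THF/H2O, rt
Reagents that add atoms: sodium perborate, [Na+].[O-]OB=O
Why: Hydroboration–oxidation of the trisubstituted ring-B olefin puts boron, then oxygen, on the CH terminus C-h by syn addition from the face opposite the axial CH2OTBS group. The enol triflate does not react with borane and the mild perborate oxidation spares it.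

Step 10
Reactants: 15 8a-[(TBS-oxy)methyl]-7-hydroxy-1,1,6-trimethyl-4a-[(TIPS-oxy)methyl]-1,4,4a,5,6,7,8,8a-octahydronaphthalen-2-yl trifluoromethanesulfonate
Product: 16 8a-[(TBS-oxy)methyl]-1,1,6-trimethyl-4a-[(TIPS-oxy)methyl]-1,4,4a,5,6,7,8,8a-octahydronaphthalen-7-ol (6-CH3 and 7-OH equatorial; ring fusion as in 12)
Conditions: Pd(OAc)2 (5 mol%), PPh3, HCO2H, Bu3N, DMF, 60 °C
Reagents that add atoms: none
Why: Palladium-catalysed formate reduction of an enol triflate (oxidative addition to zerovalent palladium, formate exchange, loss of CO2, reductive elimination) unveils the C-c=C-d olefin at a defined position.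

Step 11
Reactants: 16 8a-[(TBS-oxy)methyl]-1,1,6-trimethyl-4a-[(TIPS-oxy)methyl]-1,4,4a,5,6,7,8,8a-octahydronaphthalen-7-ol
Product: 17 8a-(hydroxymethyl)-1,1,6-trimethyl-4a-[(TIPS-oxy)methyl]-1,4,4a,5,6,7,8,8a-octahydronaphthalen-7-ol (6-CH3 and 7-OH equatorial; ring fusion as in 12)
Conditions: CSA (10 mol%), MeOH/CH2Cl2, 0 °C
Reagents that add atoms: none
Why: Acid-catalysed methanolysis removes the primary TBS ether well before the bulkier primary TIPS ether.

Step 12
Reactants: 17 8a-(hydroxymethyl)-1,1,6-trimethyl-4a-[(TIPS-oxy)methyl]-1,4,4a,5,6,7,8,8a-octahydronaphthalen-7-ol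
Product: 18 1,1,6-trimethyl-7-oxo-4a-[(TIPS-oxy)methyl]-1,4,4a,5,6,7,8,8a-octahydronaphthalene-8a-carbaldehyde (6-CH3 equatorial; ring fusion as in 12)
Conditions: Dess–Martin periodinane (2.5 equiv), NaHCO3, CH2Cl2, rt
Reagents that add atoms: none
Why: Double Dess–Martin oxidation gives the ring-B ketone and the angular aldehyde. The aldehyde has no alpha hydrogen, and ring A no longer holds a carbonyl group whose enol could reach it.

Step 13
Reactants: 18 1,1,6-trimethyl-7-oxo-4a-[(TIPS-oxy)methyl]-1,4,4a,5,6,7,8,8a-octahydronaphthalene-8a-carbaldehyde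
Product: 20 bridged silyloxy ketone (C-k bonded to C-j: bicyclo[2.2.1]heptan-2-one with bridgeheads C-f and C-j and ring A fused at C-a–C-f; C=O at C-h; OTBS on C-k syn to the C-g–C-h bridge; CH2OTIPS on C-a endo; ring-A olefin C-c=C-d), via TBS enol ether 19 (not isolated)
Conditions: TBSOTf (2.2 equiv), Et3N (3 equiv), CH2Cl2, −78 to 0 °C
Reagents that add atoms: tert-butyldimethylsilyl trifluoromethanesulfonate, CC(C)(C)[Si](C)(C)OS(=O)(=O)C(F)(F)F
Why: Intramolecular Mukaiyama aldol addition: silyl triflate and amine convert the ketone into its more substituted TBS enol ether 19, the same triflate activates the aldehyde, and C-j attacks C-k across a boat of ring B; the silyl group ends on the new oxygen, so the strained product cannot revert as a metal aldolate would. The same bond is formed when an enol ester of a 4-substituted cyclohexanone closes onto a cationic carbon of the 4-substituent to give a bornan-2-one, and only the enol ether toward C-j can cyclise, so its regioisomer toward C-g is merely recycled as ketone. The bulky silyloxonium oxygen should lie over the open C-g–C-h bridge and not over C-a with its exo ring-A methylene, which places the oxygen on C-k as in 34.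

Step 14
Reactants: 20 bridged silyloxy ketone
Product: 21 tosylhydrazone of 20 (C-h=N–NHTs)
Conditions: TsNHNH2, PPTS (cat.), EtOH, 60 °C
Reagents that add atoms: 4-methylbenzenesulfonohydrazide, Cc1ccc(cc1)S(=O)(=O)NN
Why: Condensation of the ketone with tosylhydrazide; hindered bornanone-type ketones condense on warming, and the weak acid leaves both silyl ethers in place.

Step 15
Reactants: 21 tosylhydrazone of 20
Product: 24 nortricyclene bis-silyl ether (new C-h–C-i bond; OTBS on C-k; CH2OTIPS on C-a; ring-A olefin), via sodium salt 22 (not isolated), via diazoalkane 23 (not isolated)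
Conditions: NaH, THF, rt; solvent exchange; diglyme, 150 °C
Reagents that add atoms: none
Why: Aprotic Bamford–Stevens reaction: the salt loses sulfinate, the diazoalkane loses nitrogen, and the 2-norbornylidene-type carbene inserts into the endo C–H bond at C-i that faces it across the ring, as bornan-2-ylidenes give tricyclenes. The rigid bicycle disfavours the 1,2-hydrogen shift from C-g, and the new bond can form only on the endo face, so C-h and C-i are fixed by the cage.

Step 16
Reactants: 24 nortricyclene bis-silyl ether
Product: 25 nortricyclene diol (CH2OH on C-a; OH on C-k; ring-A olefin)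
Conditions: Bu4NF, THF, rt to 50 °C
Reagents that add atoms: none
Why: Fluoride cleaves both silyl ethers; the olefin and the cyclopropane are inert to it.

Step 17
Reactants: 25 nortricyclene diol
Product: 26 nortricyclene diacetate (CH2OAc on C-a; OAc on C-k; ring-A olefin C-c=C-d)
Conditions: Ac2O, DMAP, pyridine, 40 °C
Reagents that add atoms: acetic anhydride, CC(=O)OC(C)=O
Why: Forcing acylation of the primary and of the hindered bridge hydroxyl while no other hydroxyl is present. The acetate also makes the oxygen of the CH2O arm, which overhangs C-c, too weak a nucleophile to capture the iodonium ion of step 18.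

Step 18
Reactants: 26 nortricyclene diacetate
Product: 29 tetraol (CH2OH on C-a; OH on C-k; cis-diol with axial OH on C-c and equatorial OH on C-d on the ring-A face of CH2OH), via iodo acetate 27 (not isolated), via hydroxy acetate 28 (not isolated)
Conditions: I2, AgOAc, AcOH, rt; then H2O, 90 °C; then K2CO3, MeOH, 40 °C
Reagents that add atoms: silver acetate (AgOAc), CC(=O)[O-].[Ag+]
Why: Woodward cis-hydroxylation: the iodonium ion forms on the less hindered face (that of C-k) and is opened trans-diaxially by acetate at C-c. The neighbouring acetate then displaces the axial iodide with silver assistance, giving a cis-fused acetoxonium ion on the opposite face, which water opens. Both new C–O bonds thus lie on the face of CH2OAc, and methanolysis of all acetates removes any question of which ring-A oxygen carried the acyl group.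

Step 19
Reactants: 29 tetraol
Product: 32 diol diacetate (CH2OAc on C-a; OAc on C-k; free cis-diol on C-c and C-d), via phenylboronate 30 (not isolated), via boronate diacetate 31 (not isolated)
Conditions: PhB(OH)2, pyridine, 4 Å sieves, rt; then Ac2O, DMAP, 40 °C; then pinacol, rt
Reagents that add atoms: acetic anhydride, CC(=O)OC(C)=O
Why: Transient protection of the cis-1,2-diol as its cyclic phenylboronate leaves only the primary and the bridge hydroxyl open to forcing acetylation; transesterification with pinacol then frees the diol without touching the acetates.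

Step 20
Reactants: 32 diol diacetate
Product: 34 CNP0111873.1 (target), via stannylene acetal 33 (not isolated)
Conditions: Bu2SnO, toluene, reflux with removal of water; then AcCl, 0 °C
Reagents that add atoms: acetyl chloride, CC(Cl)=O
Why: Regioselective acylation of a cis-diol through its dibutylstannylene acetal, which reacts at the equatorial oxygen (C-d). The axial C-c hydroxyl, flanked by two syn-axial carbon substituents, stays free.

## Compound list

1 | but-2-yne-1,4-diol | OCC#CCO | starting material
2 | 4-[(tert-butyldimethylsilyl)oxy]but-2-yn-1-ol | OCC#CCO[Si](C)(C)C(C)(C)C | intermediate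
3 | 5-bromo-2-methylpent-2-ene | CC(C)=CCCBr | starting material
4 | (4-methylpent-3-en-1-yl)magnesium bromide | CC(C)=CCC[Mg]Br | intermediate (not isolated)
5 | 3-{[(tert-butyldimethylsilyl)oxy]methyl}-4-(4-methylpent-3-en-1-yl)-2,5-dihydro-1,2-oxamagnesole (cyclic alkenylmagnesium alkoxide) | CC(C)=CCCC1=C(CO[Si](C)(C)C(C)(C)C)[Mg]OC1 | intermediate (not isolated)
6 | (2Z)-4-[(tert-butyldimethylsilyl)oxy]-3-iodo-2-(4-methylpent-3-en-1-yl)but-2-en-1-ol | OC/C(CCC=C(C)C)=C(\I)CO[Si](C)(C)C(C)(C)C | intermediate
7 | (2Z)-1-[(tert-butyldimethylsilyl)oxy]-2-iodo-3-(4-methylpent-3-en-1-yl)-4-[(triisopropylsilyl)oxy]but-2-ene | CC(C)[Si](C(C)C)(C(C)C)OC/C(CCC=C(C)C)=C(\I)CO[Si](C)(C)C(C)(C)C | intermediate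
8 | 4-bromo-2-methylbut-1-ene | CC(=C)CCBr | starting material
9 | (3-methylbut-3-en-1-yl)zinc bromide | CC(=C)CC[Zn]Br | intermediate (not isolated)
10 | (2E)-1-[(tert-butyldimethylsilyl)oxy]-2-(3-methylbut-3-en-1-yl)-3-(4-methylpent-3-en-1-yl)-4-[(triisopropylsilyl)oxy]but-2-ene | CC(C)[Si](C(C)C)(C(C)C)OC/C(CCC=C(C)C)=C(\CCC(C)=C)CO[Si](C)(C)C(C)(C)C | intermediate
11 | (3S)-3-[(3E)-4-{[(tert-butyldimethylsilyl)oxy]methyl}-7-methyl-3-{[(triisopropylsilyl)oxy]methyl}octa-3,7-dien-1-yl]-2,2-dimethyloxirane | CC1(C)O[C@H]1CC/C(CO[Si](C(C)C)(C(C)C)C(C)C)=C(\CO[Si](C)(C)C(C)(C)C)CCC(C)=C | intermediate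
12 | (2S,4aS,8aS)-8a-{[(tert-butyldimethylsilyl)oxy]methyl}-1,1,6-trimethyl-4a-{[(triisopropylsilyl)oxy]methyl}-1,2,3,4,4a,5,8,8a-octahydronaphthalen-2-ol | CC(C)[Si](C(C)C)(C(C)C)OC[C@]12CC[C@H](O)C(C)(C)[C@]1(CO[Si](C)(C)C(C)(C)C)CC=C(C)C2 | intermediate
13 | (4aS,8aS)-8a-{[(tert-butyldimethylsilyl)oxy]methyl}-1,1,6-trimethyl-4a-{[(triisopropylsilyl)oxy]methyl}-3,4,4a,5,8,8a-hexahydronaphthalen-2(1H)-one | CC(C)[Si](C(C)C)(C(C)C)OC[C@]12CCC(=O)C(C)(C)[C@]1(CO[Si](C)(C)C(C)(C)C)CC=C(C)C2 | intermediate
14 | (4aS,8aS)-8a-{[(tert-butyldimethylsilyl)oxy]methyl}-1,1,6-trimethyl-4a-{[(triisopropylsilyl)oxy]methyl}-1,4,4a,5,8,8a-hexahydronaphthalen-2-yl trifluoromethanesulfonate | CC(C)[Si](C(C)C)(C(C)C)OC[C@]12CC=C(OS(=O)(=O)C(F)(F)F)C(C)(C)[C@]1(CO[Si](C)(C)C(C)(C)C)CC=C(C)C2 | intermediate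
15 | 8a-[(TBS-oxy)methyl]-7-hydroxy-1,1,6-trimethyl-4a-[(TIPS-oxy)methyl]-1,4,4a,5,6,7,8,8a-octahydronaphthalen-2-yl trifluoromethanesulfonate, 6-CH3 and 7-OH equatorial and trans, ring fusion as in 12 | CC(C)[Si](C(C)C)(C(C)C)OC[C@]12CC=C(OS(=O)(=O)C(F)(F)F)C(C)(C)[C@]1(CO[Si](C)(C)C(C)(C)C)C[C@H](O)[C@@H](C)C2 | intermediate
16 | 8a-[(TBS-oxy)methyl]-1,1,6-trimethyl-4a-[(TIPS-oxy)methyl]-1,4,4a,5,6,7,8,8a-octahydronaphthalen-7-ol, 6-CH3 and 7-OH equatorial, ring fusion as in 12 | CC(C)[Si](C(C)C)(C(C)C)OC[C@]12CC=CC(C)(C)[C@]1(CO[Si](C)(C)C(C)(C)C)C[C@H](O)[C@@H](C)C2 | intermediate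
17 | 8a-(hydroxymethyl)-1,1,6-trimethyl-4a-[(TIPS-oxy)methyl]-1,4,4a,5,6,7,8,8a-octahydronaphthalen-7-ol, 6-CH3 and 7-OH equatorial, ring fusion as in 12 | CC(C)[Si](C(C)C)(C(C)C)OC[C@]12CC=CC(C)(C)[C@]1(CO)C[C@H](O)[C@@H](C)C2 | intermediate
18 | 1,1,6-trimethyl-7-oxo-4a-[(TIPS-oxy)methyl]-1,4,4a,5,6,7,8,8a-octahydronaphthalene-8a-carbaldehyde, 6-CH3 equatorial, ring fusion as in 12 | CC(C)[Si](C(C)C)(C(C)C)OC[C@]12CC=CC(C)(C)[C@]1(C=O)CC(=O)[C@@H](C)C2 | intermediate
19 | 7-(TBS-oxy)-1,1,6-trimethyl-4a-[(TIPS-oxy)methyl]-1,4,4a,5,8,8a-hexahydronaphthalene-8a-carbaldehyde (TBS enol ether) | CC(C)[Si](C(C)C)(C(C)C)OC[C@]12CC=CC(C)(C)[C@]1(C=O)CC(O[Si](C)(C)C(C)(C)C)=C(C)C2 | intermediate (not isolated)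
20 | bridged silyloxy ketone: C-k joins C-f and C-j (bicyclo[2.2.1]heptan-2-one fused to ring A at C-a–C-f), C=O at C-h, OTBS on C-k syn to the C-g–C-h bridge, CH2OTIPS on C-a endo, ring-A olefin C-c=C-d | CC(C)[Si](C(C)C)(C(C)C)OC[C@]12CC=CC(C)(C)[C@]13CC(=O)[C@](C)(C2)[C@H]3O[Si](C)(C)C(C)(C)C | intermediate
21 | tosylhydrazone of 20 | CC(C)[Si](C(C)C)(C(C)C)OC[C@]12CC=CC(C)(C)[C@]13CC(=NNS(=O)(=O)c4ccc(C)cc4)[C@](C)(C2)[C@H]3O[Si](C)(C)C(C)(C)C | intermediate
22 | sodium salt of 21 | CC(C)[Si](C(C)C)(C(C)C)OC[C@]12CC=CC(C)(C)[C@]13CC(=N[N-]S(=O)(=O)c4ccc(C)cc4)[C@](C)(C2)[C@H]3O[Si](C)(C)C(C)(C)C.[Na+] | intermediate (not isolated)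
23 | diazoalkane (diazo group on C-h) | CC(C)[Si](C(C)C)(C(C)C)OC[C@]12CC=CC(C)(C)[C@]13CC(=[N+]=[N-])[C@](C)(C2)[C@H]3O[Si](C)(C)C(C)(C)C | intermediate (not isolated)
24 | nortricyclene bis-silyl ether: cage of 34 with OTBS on C-k, CH2OTIPS on C-a and the ring-A olefin C-c=C-d | CC(C)[Si](C(C)C)(C(C)C)OC[C@]12CC=CC(C)(C)[C@]13C[C@@H]1[C@H]2[C@]1(C)[C@H]3O[Si](C)(C)C(C)(C)C | intermediate
25 | nortricyclene diol: CH2OH on C-a, OH on C-k, ring-A olefin | OC[C@]12CC=CC(C)(C)[C@]13C[C@@H]1[C@H]2[C@]1(C)[C@H]3O | intermediate
26 | nortricyclene diacetate: CH2OAc on C-a, OAc on C-k, ring-A olefin | CC(=O)OC[C@]12CC=CC(C)(C)[C@]13C[C@@H]1[C@H]2[C@]1(C)[C@H]3OC(C)=O | intermediate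
27 | iodo acetate: axial OAc on C-c (face of CH2OAc), axial I on C-d (opposite face) | CC(=O)OC[C@]12C[C@H](OC(C)=O)[C@@H](I)C(C)(C)[C@]13C[C@@H]1[C@H]2[C@]1(C)[C@H]3OC(C)=O | intermediate (not isolated)
28 | hydroxy triacetate: cis, axial OAc on C-c and equatorial OH on C-d | CC(=O)OC[C@]12C[C@H](OC(C)=O)[C@H](O)C(C)(C)[C@]13C[C@@H]1[C@H]2[C@]1(C)[C@H]3OC(C)=O | intermediate (not isolated)
29 | tetraol: CH2OH on C-a, OH on C-k, cis-diol on C-c (axial) and C-d (equatorial) | OC[C@]12C[C@H](O)[C@H](O)C(C)(C)[C@]13C[C@@H]1[C@H]2[C@]1(C)[C@H]3O | intermediate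
30 | cyclic phenylboronate of the C-c/C-d diol of 29 | OC[C@]12C[C@@H]4OB(c5ccccc5)O[C@@H]4C(C)(C)[C@]13C[C@@H]1[C@H]2[C@]1(C)[C@H]3O | intermediate (not isolated)
31 | diacetate of 30 | CC(=O)OC[C@]12C[C@@H]4OB(c5ccccc5)O[C@@H]4C(C)(C)[C@]13C[C@@H]1[C@H]2[C@]1(C)[C@H]3OC(C)=O | intermediate (not isolated)
32 | diol diacetate: CH2OAc on C-a, OAc on C-k, free cis-diol on C-c and C-d | CC(=O)OC[C@]12C[C@H](O)[C@H](O)C(C)(C)[C@]13C[C@@H]1[C@H]2[C@]1(C)[C@H]3OC(C)=O | intermediate
33 | dibutylstannylene acetal of 32 | CC(=O)OC[C@]12C[C@@H]4O[Sn](CCCC)(CCCC)O[C@@H]4C(C)(C)[C@]13C[C@@H]1[C@H]2[C@]1(C)[C@H]3OC(C)=O | intermediate (not isolated)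
34 | CNP0111873.1: ring A fused to the nortricyclene cage, CH2OAc on C-a, axial OH on C-c, equatorial OAc on C-d, OAc on C-k toward C-g | CC(=O)OC[C@]12C[C@H](O)[C@H](OC(C)=O)C(C)(C)[C@]13C[C@@H]1[C@H]2[C@]1(C)[C@H]3OC(C)=O | target

## Step count and least certain steps

Total: 20 steps. Longest linear sequence: 20 steps from 1 (bromides 3 and 8 enter as organometallic reagents made in the flask).

**Step 6 (key step).**
- What may go wrong: closure of the first ring in the five-membered mode, since both carbons of the central olefin are fully substituted; hydride migration in the opened epoxide (ketone formation) before an olefin that two allylic C–O bonds make electron-poor can attack; collapse of the C-a cation by proton loss before ring B closes; proton loss in several directions at the end.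
- Fallback (sets out from 7, returns at 12): the terminating olefin is made far more nucleophilic, and the site of termination is fixed, by an allylsilane.
  - 3-Methylbut-3-en-1-ol is doubly lithiated (BuLi, TMEDA) and C-silylated to 3-[(trimethylsilyl)methyl]but-3-en-1-ol F1.
  - Iodination (PPh3, I2, imidazole) gives 4-iodo-2-[(trimethylsilyl)methyl]but-1-ene F2.
  - Iodide 7 is epoxidised under the conditions of step 5 to the epoxy vinyl iodide F3; this is done first because the iodo-olefin is inert to the dioxirane whereas an allylsilane would compete.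
  - Negishi coupling of F3 with the zinc reagent of F2 (Zn, LiCl; PdCl2(dppf), rt) gives the allylsilane epoxide F4.
  - MeAlCl2 at −78 °C should then give the exocyclic-methylene decalinol F5 by loss of the silyl group from the beta-silyl cation at C-j.
  - Catalytic TsOH or I2 moves the double bond into the ring, to 12.

**Step 13.**
- What may go wrong: silylation toward C-g, which gives an enol ether that cannot cyclise; slow closure, because the transition state already carries much of the norbornanone strain, so that intermolecular aldol addition or attack of the ring-A olefin on the activated aldehyde competes; delivery of the aldehyde oxygen to the wrong side of C-k.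
- Fallback (sets out from 18, returns at 20):
  - CuBr2 (EtOAc/CHCl3, reflux) brominates the more substituted alpha carbon to the bromo keto aldehyde F6.
  - SmI2 (THF, −78 °C) reduces the C–Br bond to a samarium enolate that is defined at C-j and adds to the aldehyde in a Reformatsky-type closure. Its chelated transition state holds the new oxygen next to the ketone oxygen, that is syn to the carbonyl bridge.
  - The hydroxy ketone F7 is silylated at once (TBSOTf, 2,6-lutidine, −78 °C) to 20.

**Step 15.**
- What may go wrong: 1,2-hydrogen shift of the carbene to a norbornene; insertion into the C–H bonds of the neighbouring CH2OTIPS group; cationic decomposition with skeletal rearrangement if a proton source is present; loss of silyl groups at 150 °C.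
- Fallback (sets out from 20, returns at 24 through 23): hydrazine hydrate (EtOH, Et3N) gives the hydrazone F8. Oxidation with HgO (catalytic KOH, Et2O) forms diazoalkane 23 at room temperature under neutral conditions, and gentle warming or irradiation then gives 24 without strong base or high temperature.

**Step 18.**
- What may go wrong: attack of electrophilic iodine or of hot acid on the strained cyclopropane; ionisation of the cyclopropylcarbinyl acetate on C-k; opening of the iodonium ion at the wrong carbon.
- Fallback (sets out from 26, returns at 28 and so at 29 by the methanolysis of step 18):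
  - mCPBA epoxidises the olefin from the less hindered face to the epoxide F9.
  - Warm acetic acid opens it trans-diaxially to the hydroxy acetate F10 (acetate axial on C-c, hydroxyl axial on C-d on the other face).
  - Tf2O/pyridine gives the triflate F11, which the neighbouring acetate displaces with inversion at C-d; aqueous work-up of the acetoxonium ion gives 28.

**Step 2.**
- What may go wrong: beta-elimination of the silyloxy group from the alkenylmagnesium intermediate to an allene, since the magnesium-bearing carbon carries CH2OTBS; incomplete addition of the alkyl Grignard reagent.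
- Fallback (sets out from 3 and zinc reagent 9, returns at 10):
  - Ethyl 4-[(tert-butyldimethylsilyl)oxy]-3-oxobutanoate F12 is made by Roskamp reaction of [(tert-butyldimethylsilyl)oxy]acetaldehyde with ethyl diazoacetate (SnCl2).
  - Alkylation with 3 (NaH, NaI, DMF) gives the keto ester F13.
  - Chelation-controlled triflation of its sodium enolate (NaH, Tf2O, toluene, 0 °C) gives the (Z)-enol triflate F14, with the triflate cis to the ester.
  - Negishi coupling with 9 (PdCl2(dppf)) replaces the triflate with retention and gives the enoate F15.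
  - iBu2AlH reduces the ester to the allylic alcohol F16, and silylation as in step 3 gives 10.

## Further compounds

F1 | step 6 | 3-[(trimethylsilyl)methyl]but-3-en-1-ol | C[Si](C)(C)CC(=C)CCO
F2 | step 6 | 4-iodo-2-[(trimethylsilyl)methyl]but-1-ene | C[Si](C)(C)CC(=C)CCI
F3 | step 6 | epoxy vinyl iodide, (S)-epoxide of 7 | CC1(C)O[C@H]1CC/C(CO[Si](C(C)C)(C(C)C)C(C)C)=C(\CO[Si](C)(C)C(C)(C)C)I
F4 | step 6 | allylsilane epoxide, analogue of 11 with CH2SiMe3 on C-j | CC1(C)O[C@H]1CC/C(CO[Si](C(C)C)(C(C)C)C(C)C)=C(\CO[Si](C)(C)C(C)(C)C)CCC(=C)C[Si](C)(C)C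
F5 | step 6 | exocyclic-methylene decalinol, isomer of 12 with C-j=CH2 | CC(C)[Si](C(C)C)(C(C)C)OC[C@]12CC[C@H](O)C(C)(C)[C@]1(CO[Si](C)(C)C(C)(C)C)CCC(=C)C2
F6 | step 13 | bromo keto aldehyde, 18 with Br on C-j (either epimer) | CC(C)[Si](C(C)C)(C(C)C)OC[C@]12CC=CC(C)(C)[C@]1(C=O)CC(=O)C(C)(Br)C2
F7 | step 13 | bridged hydroxy ketone, 20 with free OH on C-k | CC(C)[Si](C(C)C)(C(C)C)OC[C@]12CC=CC(C)(C)[C@]13CC(=O)[C@](C)(C2)[C@H]3O
F8 | step 15 | hydrazone of 20 | CC(C)[Si](C(C)C)(C(C)C)OC[C@]12CC=CC(C)(C)[C@]13CC(=NN)[C@](C)(C2)[C@H]3O[Si](C)(C)C(C)(C)C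
F9 | step 18 | ring-A epoxide of 26 on the face of C-k | CC(=O)OC[C@]12C[C@H]4O[C@H]4C(C)(C)[C@]13C[C@@H]1[C@H]2[C@]1(C)[C@H]3OC(C)=O
F10 | step 18 | trans-diaxial hydroxy acetate, OAc on C-c and OH on C-d | CC(=O)OC[C@]12C[C@H](OC(C)=O)[C@@H](O)C(C)(C)[C@]13C[C@@H]1[C@H]2[C@]1(C)[C@H]3OC(C)=O
F11 | step 18 | triflate of F10 | CC(=O)OC[C@]12C[C@H](OC(C)=O)[C@@H](OS(=O)(=O)C(F)(F)F)C(C)(C)[C@]13C[C@@H]1[C@H]2[C@]1(C)[C@H]3OC(C)=O
F12 | step 2 | ethyl 4-[(tert-butyldimethylsilyl)oxy]-3-oxobutanoate | CCOC(=O)CC(=O)CO[Si](C)(C)C(C)(C)C
F13 | step 2 | ethyl 2-{[(tert-butyldimethylsilyl)oxy]acetyl}-6-methylhept-5-enoate (racemic) | CCOC(=O)C(CCC=C(C)C)C(=O)CO[Si](C)(C)C(C)(C)C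
F14 | step 2 | ethyl (2Z)-4-[(tert-butyldimethylsilyl)oxy]-2-(4-methylpent-3-en-1-yl)-3-{[(trifluoromethyl)sulfonyl]oxy}but-2-enoate | CCOC(=O)/C(CCC=C(C)C)=C(\OS(=O)(=O)C(F)(F)F)CO[Si](C)(C)C(C)(C)C
F15 | step 2 | ethyl (2E)-3-{[(tert-butyldimethylsilyl)oxy]methyl}-6-methyl-2-(4-methylpent-3-en-1-yl)hepta-2,6-dienoate | CCOC(=O)/C(CCC=C(C)C)=C(\CCC(C)=C)CO[Si](C)(C)C(C)(C)C
F16 | step 2 | (2E)-3-{[(tert-butyldimethylsilyl)oxy]methyl}-6-methyl-2-(4-methylpent-3-en-1-yl)hepta-2,6-dien-1-ol | OC/C(CCC=C(C)C)=C(\CCC(C)=C)CO[Si](C)(C)C(C)(C)C
A1 | alternative 1 | cage monoacetate with free CH2OH and ring-A carbonate | OC[C@]12C[C@@H]4OC(=O)O[C@@H]4C(C)(C)[C@]13C[C@@H]1[C@H]2[C@]1(C)[C@H]3OC(C)=O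
A2 | alternative 2 | cis-fused 2-methylhydrindenone dimethyl ketal | CC(C)(C)[Si](C)(C)OC[C@]12C[C@H](OCOC)C(OC)(OC)C(C)(C)[C@H]1C(=O)C(C)=C2
A3 | alternative 3 | nortricyclanone methyl ester with ring-A side chain | CC(C)(C)[Si](C)(C)OC[C@@H]1OC(C)(C)O[C@@H]1C(C)(C)[C@]23C[C@@H]4[C@H]([C@@H]2C(=O)OC)[C@]4(C)C3=O
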